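A direct plan would join 3,4,5-trihydroxybenzaldehyde A1 and 6-bromo-2-fluoro-3-methoxybenzaldehyde A2 by SNAr to the diaryl ether dialdehyde A3, brominate its resorcinol ring to dibromide A4, attach both lactone arms by a double Stille coupling with ethyl (Z)-3-(tributylstannyl)prop-2-enoate A5 to reach coumarin dialdehyde A6, and end with a double Dakin oxidation and lactonisation.
Its weakest steps would be:
- the SNAr etherification, because one of three phenols of an air-sensitive pyrogallol would have to attack a carbon flanked by two ortho substituents;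
- the double Stille coupling, because two hindered aryl bromides next to free phenols and formyl groups would have to couple with a stoichiometric tin reagent without loss of Z geometry;
- the twofold formyl-to-hydroxyl oxidation, because a peracid would act beside acrylate units and the step would add length without complexity.

The route proposed here never couples two arenes. Phenol 1 is O-alkylated to an aryloxyacetic acid, and ring B (C4a, C5, C6, C7, C8, C8a of the dihydroxycoumarin half) is built around that O–CH2–C(=O) unit. Its CH2 becomes C8 and its carbonyl carbon C8a; two molecules of an ynol ether supply C7–C6 and C5–C4a, using the alternating oxygens at C5, C7 and C8a. The key step closes ring B, sets the aryloxy carbon between two oxygenated carbons and leaves C8a–OH as the only free phenol, so the later lactonisation is unambiguous. No hindered SNAr, tin coupling or formyl-to-hydroxyl oxidation is needed.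

Key step: step 4

Remark: 8-hydroxy-7-methoxy-2H-chromen-2-one (daphnetin 7-methyl ether) is assumed to be purchasable; unprimed locants refer to the dihydroxycoumarin half, primed locants to the methoxycoumarin half.

Step 1
Reactants: 1 8-hydroxy-7-methoxy-2H-chromen-2-one; 2 tert-butyl bromoacetate
Product: 4 2-[(7-methoxy-2-oxo-2H-chromen-8-yl)oxy]acetic acid, via tert-butyl ester 3 (not isolated)
Conditions: K2CO3, acetone, reflux; filter, evaporate; then TFA, CH2Cl2, rt
Reagents that add atoms: none
Why: Williamson O-alkylation (SN2) of the 8-phenoxide at a primary α-bromo ester carbon makes the future C8–O bond without any aryl–oxygen coupling, and acid-catalysed loss of isobutene frees the acid without opening the lactone; no stereocentre is formed.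

Step 2
Reactants: 5 propan-2-ol; 6 trichloroethylene
Product: 10 2-(ethynyloxy)propane, via dichlorovinyl ether 7 (not isolated), via chloroalkyne 8 (not isolated), via lithium acetylide 9 (not isolated)
Conditions: KH, THF, 0 °C; Cl2C=CHCl, −50 °C → rt; n-BuLi (2.4 equiv, pentane), −78 → −40 °C; MeOH, −78 °C; pentane/H2O work-up, fractional distillation
Reagents that add atoms: none
Why: Alkynyl ether synthesis by the dichlorovinyl ether route, in which the alkoxide adds to dichloroacetylene generated in situ, n-BuLi eliminates HCl and exchanges the remaining chlorine for lithium, and methanol protonates the acetylide; no stereocentre is formed.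

Step 3
Reactants: 4 2-[(7-methoxy-2-oxo-2H-chromen-8-yl)oxy]acetic acid; 10 2-(ethynyloxy)propane
Product: 13 4-[(7-methoxy-2-oxo-2H-chromen-8-yl)oxy]-3-(propan-2-yloxy)cyclobut-2-en-1-one (racemic), via acid chloride 11 (not isolated), via aryloxyketene 12 (not isolated)
Conditions: (COCl)2, DMF (cat.), CH2Cl2, 0 °C → rt; evaporate; then slow addition to 10 (2 equiv), Et3N (1.2 equiv), CH2Cl2, 0 °C → rt
Reagents that add atoms: none
Why: Dehydrochlorination of the acid chloride gives the aryloxyketene, which is trapped in a [2+2] cycloaddition by the ynol ether with its nucleophilic CH terminus bonding to the ketene carbonyl carbon, so the alkoxy group sits at C3 and the aryloxy group at C4; the C4 stereocentre forms as a racemate and is erased on aromatisation.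

Step 4
Reactants: 13 4-[(7-methoxy-2-oxo-2H-chromen-8-yl)oxy]-3-(propan-2-yloxy)cyclobut-2-en-1-one; 10 2-(ethynyloxy)propane
Product: 18 8-[2-hydroxy-4,6-bis(propan-2-yloxy)phenoxy]-7-methoxy-2H-chromen-2-one, via vinylketene 14 (not isolated), via alkenylcyclobutenone 15 (not isolated), via dienylketene 16 (not isolated), via cyclohexadienone 17 (not isolated)
Conditions: 10 (3 equiv), toluene, 70 °C, sealed tube, slow addition of 13
Reagents that add atoms: none
Why: Heating opens cyclobutenone 13 by conrotatory 4π electrocyclic ring opening (aryloxy group rotating outward) to vinylketene 14, whose ketene carbon is attacked by the nucleophilic CH terminus of ynol ether 10 in a regioselective [2+2] cycloaddition that gives alkenylcyclobutenone 15. A second, reversible 4π opening gives dienylketene 16, and the rotamer with the alkenyl group turned inward closes ring B by a thermal disrotatory 6π electrocyclisation that forms the C8–C8a bond; tautomerisation of cyclohexadienone 17 gives the phenol. This is the Danheiser benzannulation of a cyclobutenone with an alkoxyalkyne. The stereocentres of 13, 15 and 17 are transient and racemic and vanish on aromatisation, so none has to be controlled. The step needs regiocontrol in the [2+2] event, which the polarisation of the partners secures (electrophilic ketene carbon, nucleophilic β-carbon of the ynol ether), so the ketene oxygen ends as the only free hydroxyl, at C8a next to the aryloxy carbon C8, with the ether oxygens at C5 and C7. The electron-poor C3'=C4' bond of the coumarin in the aryloxy group is not a ketenophile and stays out of the cascade.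

Step 5
Reactants: 18 8-[2-hydroxy-4,6-bis(propan-2-yloxy)phenoxy]-7-methoxy-2H-chromen-2-one; 19 ethyl prop-2-ynoate
Product: 21 8-[(7-methoxy-2-oxo-2H-chromen-8-yl)oxy]-5,7-bis(propan-2-yloxy)-2H-chromen-2-one, via (Z)-cinnamate 20 (not isolated)
Conditions: Pd(OAc)2 (5 mol %), NaOAc, HCO2H, rt
Reagents that add atoms: none
Why: Palladium-catalysed hydroarylation of the alkynoate (a Pechmann-type coumarin annulation) at the only C–H ortho to the single free phenol gives the (Z)-cinnamate, which lactonises at once, and because the other two ring oxygens are capped only the 8-aryloxy coumarin can form.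

Step 6
Reactants: 21 8-[(7-methoxy-2-oxo-2H-chromen-8-yl)oxy]-5,7-bis(propan-2-yloxy)-2H-chromen-2-one
Product: 22 5,7-dihydroxy-8-[(7-methoxy-2-oxo-2H-chromen-8-yl)oxy]-2H-chromen-2-one
Conditions: BCl3 (5 equiv), CH2Cl2, −78 → 0 °C; then H2O
Reagents that add atoms: none
Why: Lewis acid dealkylation in which BCl3 ionises the secondary isopropyl aryl ethers (isopropyl cation trapped as chloride) much faster than it attacks the methyl ether, so both isopropyl groups should fall while the 7'-methoxy group and both lactones stay.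

**Compound list**
1 | 8-hydroxy-7-methoxy-2H-chromen-2-one | COc1ccc2ccc(=O)oc2c1O | starting material
2 | tert-butyl bromoacetate | CC(C)(C)OC(=O)CBr | starting material
3 | tert-butyl 2-[(7-methoxy-2-oxo-2H-chromen-8-yl)oxy]acetate (not isolated) | COc1ccc2ccc(=O)oc2c1OCC(=O)OC(C)(C)C | intermediate
4 | 2-[(7-methoxy-2-oxo-2H-chromen-8-yl)oxy]acetic acid | COc1ccc2ccc(=O)oc2c1OCC(=O)O | intermediate
5 | propan-2-ol | CC(C)O | starting material
6 | trichloroethylene | ClC=C(Cl)Cl | starting material
7 | (E)-1,2-dichloro-1-(propan-2-yloxy)ethene (not isolated) | Cl/C=C(/Cl)OC(C)C | intermediate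
8 | 1-chloro-2-(propan-2-yloxy)ethyne (not isolated) | ClC#COC(C)C | intermediate
9 | lithium 2-(propan-2-yloxy)ethynide (not isolated) | [Li]C#COC(C)C | intermediate
10 | 2-(ethynyloxy)propane | C#COC(C)C | intermediate
11 | 2-[(7-methoxy-2-oxo-2H-chromen-8-yl)oxy]acetyl chloride (not isolated) | COc1ccc2ccc(=O)oc2c1OCC(=O)Cl | intermediate
12 | 2-[(7-methoxy-2-oxo-2H-chromen-8-yl)oxy]ethen-1-one (not isolated) | COc1ccc2ccc(=O)oc2c1OC=C=O | intermediate
13 | 4-[(7-methoxy-2-oxo-2H-chromen-8-yl)oxy]-3-(propan-2-yloxy)cyclobut-2-en-1-one (racemic) | CC(C)OC1=CC(=O)C1Oc1c(OC)ccc2ccc(=O)oc12 | intermediate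
14 | (3Z)-4-[(7-methoxy-2-oxo-2H-chromen-8-yl)oxy]-3-(propan-2-yloxy)buta-1,3-dien-1-one (not isolated) | O=C=C/C(OC(C)C)=C/Oc1c(OC)ccc2ccc(=O)oc12 | intermediate
15 | 4-{(1Z)-2-[(7-methoxy-2-oxo-2H-chromen-8-yl)oxy]-1-(propan-2-yloxy)ethenyl}-3-(propan-2-yloxy)cyclobut-2-en-1-one (racemic, not isolated) | CC(C)OC1=CC(=O)C1/C(OC(C)C)=C/Oc1c(OC)ccc2ccc(=O)oc12 | intermediate
16 | (3E,5Z)-6-[(7-methoxy-2-oxo-2H-chromen-8-yl)oxy]-3,5-bis(propan-2-yloxy)hexa-1,3,5-trien-1-one (not isolated) | O=C=C/C(OC(C)C)=C\C(OC(C)C)=C\Oc1c(OC)ccc2ccc(=O)oc12 | intermediate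
17 | 6-[(7-methoxy-2-oxo-2H-chromen-8-yl)oxy]-3,5-bis(propan-2-yloxy)cyclohexa-2,4-dien-1-one (racemic, not isolated) | O=C1C=C(OC(C)C)C=C(OC(C)C)C1Oc1c(OC)ccc2ccc(=O)oc12 | intermediate
18 | 8-[2-hydroxy-4,6-bis(propan-2-yloxy)phenoxy]-7-methoxy-2H-chromen-2-one | COc1ccc2ccc(=O)oc2c1Oc1c(O)cc(OC(C)C)cc1OC(C)C | intermediate
19 | ethyl prop-2-ynoate | C#CC(=O)OCC | starting material
20 | ethyl (2Z)-3-{2-hydroxy-3-[(7-methoxy-2-oxo-2H-chromen-8-yl)oxy]-4,6-bis(propan-2-yloxy)phenyl}prop-2-enoate (not isolated) | CCOC(=O)/C=C\c1c(O)c(Oc2c(OC)ccc3ccc(=O)oc23)c(OC(C)C)cc1OC(C)C | intermediate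
21 | 8-[(7-methoxy-2-oxo-2H-chromen-8-yl)oxy]-5,7-bis(propan-2-yloxy)-2H-chromen-2-one | COc1ccc2ccc(=O)oc2c1Oc1c(OC(C)C)cc(OC(C)C)c2ccc(=O)oc12 | intermediate
22 | 5,7-dihydroxy-8-[(7-methoxy-2-oxo-2H-chromen-8-yl)oxy]-2H-chromen-2-one | COc1ccc2ccc(=O)oc2c1Oc1c(O)cc(O)c2ccc(=O)oc12 | target

Total step count: 6. Longest linear sequence: 5 steps (1 → 4 → 13 → 18 → 21 → 22); step 2 is a one-step side branch that makes reagent 10.

**Steps most likely to fail**

Step 4. The electron-rich vinylketene may dimerise or acylate the phenol product faster than it is trapped by the ynol ether, and the ynol ether may fragment thermally (retro-ene loss of propene) before the cascade is complete. The fallback sets out from compound 1 and comes back at compound 21. Commercial 5,7-dihydroxy-2H-chromen-2-one F1 would be O-alkylated twice with 2-bromopropane (K2CO3, DMF) to 5,7-bis(propan-2-yloxy)-2H-chromen-2-one F2. Iodination at C8 with N-iodosuccinimide (TFA cat., MeCN) would give 8-iodo-5,7-bis(propan-2-yloxy)-2H-chromen-2-one F3. An Ullmann etherification of F3 with phenol 1 (CuI, N,N-dimethylglycine, Cs2CO3, dioxane, 100 °C) would then give 21.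

Step 3. The aryloxyketene may dimerise, or the acid chloride may acylate the ynol ether before dehydrochlorination, so that little cyclobutenone forms. The fallback sets out from compound 1 and comes back at compound 13. Commercial 3,4-bis(propan-2-yloxy)cyclobut-3-ene-1,2-dione F4 would be reduced with LiAlH(Ot-Bu)3 to 4-hydroxy-2,3-bis(propan-2-yloxy)cyclobut-2-en-1-one F5. Treatment with HCl would convert F5 into 3-(propan-2-yloxy)cyclobut-3-ene-1,2-dione F6. Reduction of its carbonyl outside the vinylogous ester (NaBH4, CeCl3·7H2O, MeOH, −78 °C) would give 4-hydroxy-3-(propan-2-yloxy)cyclobut-2-en-1-one F7. Mitsunobu etherification of F7 with phenol 1 (PPh3, diisopropyl azodicarboxylate, THF) would give 13.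

Step 5. Hydroarylation may take place at the C–H para to the phenol, between the two isopropoxy groups, to give a cinnamate that cannot lactonise, or a second alkynoate may add. The fallback sets out from compound 18 and comes back at compound 21. Magnesium-mediated ortho-formylation (MgCl2, Et3N, paraformaldehyde, MeCN, reflux) would give 2-hydroxy-3-[(7-methoxy-2-oxo-2H-chromen-8-yl)oxy]-4,6-bis(propan-2-yloxy)benzaldehyde F8. A Wittig reaction with ethyl (triphenylphosphoranylidene)acetate in N,N-diethylaniline at reflux would pass through ethyl (2E)-3-{2-hydroxy-3-[(7-methoxy-2-oxo-2H-chromen-8-yl)oxy]-4,6-bis(propan-2-yloxy)phenyl}prop-2-enoate F9, which would isomerise and lactonise in the hot medium to 21.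

**Further compounds**
F1 | step 4 | 5,7-dihydroxy-2H-chromen-2-one | O=c1ccc2c(O)cc(O)cc2o1
F2 | step 4 | 5,7-bis(propan-2-yloxy)-2H-chromen-2-one | CC(C)Oc1cc(OC(C)C)c2ccc(=O)oc2c1
F3 | step 4 | 8-iodo-5,7-bis(propan-2-yloxy)-2H-chromen-2-one | CC(C)Oc1cc(OC(C)C)c2ccc(=O)oc2c1I
F4 | step 3 | 3,4-bis(propan-2-yloxy)cyclobut-3-ene-1,2-dione | CC(C)OC1=C(OC(C)C)C(=O)C1=O
F5 | step 3 | 4-hydroxy-2,3-bis(propan-2-yloxy)cyclobut-2-en-1-one (racemic) | CC(C)OC1=C(OC(C)C)C(=O)C1O
F6 | step 3 | 3-(propan-2-yloxy)cyclobut-3-ene-1,2-dione | CC(C)OC1=CC(=O)C1=O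
F7 | step 3 | 4-hydroxy-3-(propan-2-yloxy)cyclobut-2-en-1-one (racemic) | CC(C)OC1=CC(=O)C1O
F8 | step 5 | 2-hydroxy-3-[(7-methoxy-2-oxo-2H-chromen-8-yl)oxy]-4,6-bis(propan-2-yloxy)benzaldehyde | O=Cc1c(O)c(Oc2c(OC)ccc3ccc(=O)oc23)c(OC(C)C)cc1OC(C)C
F9 | step 5 | ethyl (2E)-3-{2-hydroxy-3-[(7-methoxy-2-oxo-2H-chromen-8-yl)oxy]-4,6-bis(propan-2-yloxy)phenyl}prop-2-enoate | CCOC(=O)/C=C/c1c(O)c(Oc2c(OC)ccc3ccc(=O)oc23)c(OC(C)C)cc1OC(C)C
A1 | direct plan | 3,4,5-trihydroxybenzaldehyde | O=Cc1cc(O)c(O)c(O)c1
A2 | direct plan | 6-bromo-2-fluoro-3-methoxybenzaldehyde | COc1ccc(Br)c(C=O)c1F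
A3 | direct plan | 6-bromo-2-(4-formyl-2,6-dihydroxyphenoxy)-3-methoxybenzaldehyde | COc1ccc(Br)c(C=O)c1Oc1c(O)cc(C=O)cc1O
A4 | direct plan | 6-bromo-2-(3-bromo-4-formyl-2,6-dihydroxyphenoxy)-3-methoxybenzaldehyde | COc1ccc(Br)c(C=O)c1Oc1c(O)cc(C=O)c(Br)c1O
A5 | direct plan | ethyl (Z)-3-(tributylstannyl)prop-2-enoate | CCCC[Sn](CCCC)(CCCC)/C=C\C(=O)OCC
A6 | direct plan | ethyl (2Z)-3-{2-formyl-3-[(5-formyl-7-hydroxy-2-oxo-2H-chromen-8-yl)oxy]-4-methoxyphenyl}prop-2-enoate | CCOC(=O)/C=C\c1ccc(OC)c(Oc2c(O)cc(C=O)c3ccc(=O)oc23)c1C=O
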